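The oxolane (O1, C2–C5) is disconnected at C3–C4 and at the bond between the exocyclic CH2 on C4 and its guaiacyl ring. One operation forms both: a C3 radical, released reductively from an oxirane, closes 5-exo onto an O-allyl group, and the resulting CH2 radical is arylated at nickel. The step exploits the 2,3-trans-3,4-cis substituent pattern around ring carbons C2, C3 and C4, which a chair-like closure relays from C2 alone. The precursor is the allyl ether of an erythro (1S,2R)-1-aryl-2,3-epoxypropan-1-ol from a Sharpless resolution. Both phenols travel as triisopropylsilyl (TIPS) ethers, so that no hydrogenolysis ever meets the benzylic C2–O1 bond of the finished oxolane.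

Key step: step 6

Remark: oxolane numbering O1, C2 (aryl), C3 (CH2O–acyl), C4 (CH2–aryl), C5 is used throughout; with L-(+)-DIPT the (R)-allylic alcohol is the fast enantiomer and gives the erythro epoxy alcohol with an (S) carbinol carbon and an (R) oxirane carbon (the carbinol keeps its geometry, only its CIP ranking changes), and the oxirane configuration is erased in step 6.

Step 1
Reactants: 1 vanillin (4-hydroxy-3-methoxybenzaldehyde)
Product: 2 3-methoxy-4-(triisopropylsilyloxy)benzaldehyde
Conditions: TIPSCl, imidazole, DMF, rt
Reagents that add atoms: triisopropylsilyl chloride, CC(C)[Si](Cl)(C(C)C)C(C)C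
Why: Imidazole-promoted O-silylation of a phenol is reliable, and the hindered aryl TIPS ether should withstand the Grignard reagent, the sodium alkoxide and the reducing metals met later, yet leave with fluoride at the end.

Step 2
Reactants: 2 3-methoxy-4-(triisopropylsilyloxy)benzaldehyde; 3 vinylmagnesium bromide
Product: 4 racemic 1-[3-methoxy-4-(triisopropylsilyloxy)phenyl]prop-2-en-1-ol
Conditions: THF, −78 → 0 °C; then aq NH4Cl
Reagents that add atoms: none
Why: Grignard 1,2-addition to a non-enolisable aromatic aldehyde should give the allylic alcohol as a racemate, whose carbinol stereocentre is sorted out in step 3.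

Step 3
Reactants: 4 racemic 1-[3-methoxy-4-(triisopropylsilyloxy)phenyl]prop-2-en-1-ol
Product: 5 (S)-[3-methoxy-4-(triisopropylsilyloxy)phenyl][(R)-oxiran-2-yl]methanol (erythro)
Conditions: Ti(OiPr)4 (10 mol %), L-(+)-DIPT (15 mol %), tBuOOH (0.45 equiv), 4 Å MS, CH2Cl2, −20 °C
Reagents that add atoms: tert-butyl hydroperoxide, CC(C)(C)OO
Why: Sharpless kinetic resolution: the titanium–L-(+)-tartrate catalyst should epoxidise the (R)-alcohol far faster than the (S)-alcohol and deliver oxygen to the alkene face that gives the erythro isomer, so the carbinol configuration (future C2) is selected by the tartrate and the oxirane carbon is set by the same reagent control, while the substoichiometric charge of tBuOOH should keep the slow enantiomer out of the product.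

Step 4
Reactants: 5 (S)-[3-methoxy-4-(triisopropylsilyloxy)phenyl][(R)-oxiran-2-yl]methanol; 6 allyl bromide
Product: 7 (R)-2-[(S)-(allyloxy)[3-methoxy-4-(triisopropylsilyloxy)phenyl]methyl]oxirane
Conditions: NaH, Bu4NI (cat.), THF, 0 °C → rt
Reagents that add atoms: none
Why: Williamson etherification of the sodium alkoxide by the reactive allylic bromide in THF at low temperature should be faster than epoxide migration, and neither stereocentre is touched.

Step 5
Reactants: 8 4-bromo-2-methoxyphenol
Product: 9 (4-bromo-2-methoxyphenoxy)triisopropylsilane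
Conditions: TIPSCl, imidazole, DMF, rt
Reagents that add atoms: triisopropylsilyl chloride, CC(C)[Si](Cl)(C(C)C)C(C)C
Why: The same phenol O-silylation as in step 1 should give the aryl bromide partner with its protecting group matched to 7.

Step 6
Reactants: 7 (R)-2-[(S)-(allyloxy)[3-methoxy-4-(triisopropylsilyloxy)phenyl]methyl]oxirane; 9 (4-bromo-2-methoxyphenoxy)triisopropylsilane (1.5 equiv)
Product: 12 [(2R,3S,4S)-2-[3-methoxy-4-(triisopropylsilyloxy)phenyl]-4-[3-methoxy-4-(triisopropylsilyloxy)benzyl]oxolan-3-yl]methanol, via C3 radical Cp2Ti(Cl) alkoxide 10 (not isolated), via oxolan-4-ylmethyl radical Cp2Ti(Cl) alkoxide 11 (not isolated)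
Conditions: NiBr2·diglyme (5 mol %), 4,4′-di-tert-butyl-2,2′-bipyridine (5 mol %), Cp2TiCl2 (20 mol %), Mn powder (3 equiv), Et3N·HCl (1.5 equiv), DMPU, rt
Reagents that add atoms: none
Why: Proposed new method: Cp2TiCl (trivalent titanium, formed from Cp2TiCl2 and Mn) should cleave the oxirane of 7 homolytically at its internal carbon to give the secondary C3 radical 10, which closes onto the allyl ether to the primary radical 11; 11 should then be captured by nickel that has already inserted, from its zerovalent state, into the C–Br bond of 9, and reductive elimination from the resulting trivalent nickel species makes the CH2–aryl bond while Et3N·HCl frees the alcohol and Mn turns over both metals. The closest known reaction types are the Cp2TiCl radical cyclisation of epoxy allyl ethers, the titanium/nickel reductive arylation of epoxides by aryl bromides and the nickel cyclisation–arylation of alkenyl halides; their union in one flask is the untested part. The oxolane closes in the 5-exo-trig mode through the new C3–C4 bond. C3 and C4 are both set under control of the C2 stereocentre in a chair-like transition state: the C2 aryl group sits pseudo-equatorial, the CH2O–titanium arm on the planar radical carbon turns away from it (2,3-trans) and the alkene CH2 ends cis to that arm (3,4-cis), whereas the oxirane configuration is erased. The step needs ring closure to come before any bimolecular capture of 10 by nickel or titanium, and the ether oxygen in the tether, which puts this 3-oxahex-5-enyl closure among the fastest 5-exo cyclisations, together with the low metal loadings should secure that order, leaving the unhindered primary radical 11 as the partner for nickel.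

Step 7
Reactants: 12 [(2R,3S,4S)-2-[3-methoxy-4-(triisopropylsilyloxy)phenyl]-4-[3-methoxy-4-(triisopropylsilyloxy)benzyl]oxolan-3-yl]methanol; 13 (R)-2-methylbutanoic acid
Product: 14 [(2R,3S,4S)-2-[3-methoxy-4-(triisopropylsilyloxy)phenyl]-4-[3-methoxy-4-(triisopropylsilyloxy)benzyl]oxolan-3-yl]methyl (2R)-2-methylbutanoate
Conditions: DCC, DMAP (cat.), CH2Cl2, 0 °C → rt
Reagents that add atoms: none
Why: Steglich esterification of the unhindered primary alcohol should be clean, and under these neutral conditions with only catalytic DMAP the α-stereocentre of the acid should not enolise, while no ring stereocentre is involved.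

Step 8
Reactants: 14 [(2R,3S,4S)-2-[3-methoxy-4-(triisopropylsilyloxy)phenyl]-4-[3-methoxy-4-(triisopropylsilyloxy)benzyl]oxolan-3-yl]methyl (2R)-2-methylbutanoate
Product: 15 [(2R,3S,4S)-2-(4-hydroxy-3-methoxyphenyl)-4-(4-hydroxy-3-methoxybenzyl)oxolan-3-yl]methyl (2R)-2-methylbutanoate (target)
Conditions: Bu4NF, AcOH, THF, 0 °C
Reagents that add atoms: none
Why: Fluoride-induced cleavage of the two aryl silyl ethers should be fast at 0 °C, and the acetic acid buffer keeps the medium near neutral so that the ester, its α-stereocentre and the benzylic C2–O1 ether should pass unchanged.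

Compound list
1 | vanillin (4-hydroxy-3-methoxybenzaldehyde) | COc1cc(C=O)ccc1O | starting material
2 | 3-methoxy-4-(triisopropylsilyloxy)benzaldehyde | COc1cc(C=O)ccc1O[Si](C(C)C)(C(C)C)C(C)C | intermediate
3 | vinylmagnesium bromide | C=C[Mg]Br | starting material
4 | racemic 1-[3-methoxy-4-(triisopropylsilyloxy)phenyl]prop-2-en-1-ol | C=CC(O)c1ccc(O[Si](C(C)C)(C(C)C)C(C)C)c(OC)c1 | intermediate
5 | (S)-[3-methoxy-4-(triisopropylsilyloxy)phenyl][(R)-oxiran-2-yl]methanol, erythro (1S,2R) epoxy alcohol | O[C@@H](c1ccc(O[Si](C(C)C)(C(C)C)C(C)C)c(OC)c1)[C@H]1CO1 | intermediate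
6 | allyl bromide | C=CCBr | starting material
7 | (R)-2-[(S)-(allyloxy)[3-methoxy-4-(triisopropylsilyloxy)phenyl]methyl]oxirane, precursor of the key step | C=CCO[C@@H](c1ccc(O[Si](C(C)C)(C(C)C)C(C)C)c(OC)c1)[C@H]1CO1 | intermediate
8 | 4-bromo-2-methoxyphenol | COc1cc(Br)ccc1O | starting material
9 | (4-bromo-2-methoxyphenoxy)triisopropylsilane | COc1cc(Br)ccc1O[Si](C(C)C)(C(C)C)C(C)C | intermediate
10 | secondary C3 radical from oxirane opening, as its Cp2Ti(Cl) alkoxide (tetravalent titanium), formed in the flask in step 6 | C=CCO[C@@H](c1ccc(O[Si](C(C)C)(C(C)C)C(C)C)c(OC)c1)[CH]CO[Ti](Cl)(C1C=CC=C1)C1C=CC=C1 | intermediate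
11 | cyclised (2R,3S,4S)-oxolan-4-ylmethyl radical, as its Cp2Ti(Cl) alkoxide (tetravalent titanium), formed in the flask in step 6 | Cl[Ti](C1C=CC=C1)(C1C=CC=C1)OC[C@@H]1[C@H]([CH2])CO[C@H]1c1ccc(O[Si](C(C)C)(C(C)C)C(C)C)c(OC)c1 | intermediate
12 | [(2R,3S,4S)-2-[3-methoxy-4-(triisopropylsilyloxy)phenyl]-4-[3-methoxy-4-(triisopropylsilyloxy)benzyl]oxolan-3-yl]methanol, product of the key step | OC[C@@H]1[C@H](Cc2ccc(O[Si](C(C)C)(C(C)C)C(C)C)c(OC)c2)CO[C@H]1c1ccc(O[Si](C(C)C)(C(C)C)C(C)C)c(OC)c1 | intermediate
13 | (R)-2-methylbutanoic acid | CC[C@@H](C)C(=O)O | starting material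
14 | [(2R,3S,4S)-2-[3-methoxy-4-(triisopropylsilyloxy)phenyl]-4-[3-methoxy-4-(triisopropylsilyloxy)benzyl]oxolan-3-yl]methyl (2R)-2-methylbutanoate | CC[C@@H](C)C(=O)OC[C@@H]1[C@H](Cc2ccc(O[Si](C(C)C)(C(C)C)C(C)C)c(OC)c2)CO[C@H]1c1ccc(O[Si](C(C)C)(C(C)C)C(C)C)c(OC)c1 | intermediate
15 | [(2R,3S,4S)-2-(4-hydroxy-3-methoxyphenyl)-4-(4-hydroxy-3-methoxybenzyl)oxolan-3-yl]methyl (2R)-2-methylbutanoate | CC[C@@H](C)C(=O)OC[C@@H]1[C@H](Cc2ccc(O)c(OC)c2)CO[C@H]1c1ccc(O)c(OC)c1 | target

Total step count: 8. Longest linear sequence: 7 (steps 1–4 and 6–8; step 5 is a one-step side branch).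

Steps most likely to fail

Step 6 (proposed new method). The two metal cycles may fail to mesh. Nickel may arylate the C3 radical before it closes. Titanium may reduce the cyclised radical, so that the chain ends with hydrogen instead of aryl. The oxirane may be deoxygenated, or closure may leak to the 3,4-trans face. The fallback uses known chemistry only, sets out from 7 and returns at 12. Aldehyde 2 is methylenated (Ph3P=CH2, THF, 0 °C, Wittig reaction) to 3-methoxy-4-(triisopropylsilyloxy)styrene F1. Cross-metathesis of 7 with an excess of F1 (second-generation Grubbs catalyst, CH2Cl2, 40 °C) should give (R)-2-[(S)-{[(E)-3-[3-methoxy-4-(triisopropylsilyloxy)phenyl]prop-2-enyl]oxy}[3-methoxy-4-(triisopropylsilyloxy)phenyl]methyl]oxirane F2. Stoichiometric Cp2TiCl (Cp2TiCl2, Zn dust, THF, rt; then aq NaH2PO4) should then open the oxirane, and the C3 radical closes 5-exo onto the styrenyl alkene with the same chair-like bias. The benzylic radical is reduced by a second Cp2TiCl and protonated to the CH2–aryl group of 12. The aryl ring is thus in place before the radical step and no nickel is needed.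

Step 3. Incomplete rate discrimination between the two enantiomers would erode the enantiomeric purity of the epoxy alcohol. Lewis-acid-induced allylic transposition or oxirane opening of the electron-rich substrate would cost material. The fallback sets out from 4 and returns at 5, and resolves in the opposite sense. Alcohol 4 is epoxidised with D-(−)-DIPT, Ti(OiPr)4 and tBuOOH (0.6 equiv, 4 Å MS, CH2Cl2, −20 °C), so that the unwanted (S)-alcohol is consumed. (R)-1-[3-methoxy-4-(triisopropylsilyloxy)phenyl]prop-2-en-1-ol F3 is recovered at a conversion past one half, where the unreacted alcohol should be enantiopure even with a modest rate ratio. F3 is then epoxidised with L-(+)-DIPT, Ti(OiPr)4 and tBuOOH (matched pair, erythro) to 5.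

Step 4. The epoxy alkoxide may undergo Payne rearrangement (migration of the oxirane toward the benzylic carbon) or take a silyl group from an aryl ether before it is allylated. The fallback sets out from 5 and returns at 7. It is a Tsuji–Trost O-allylation under neutral conditions with allyl tert-butyl carbonate and Pd(PPh3)4 (cat.) in THF at 60 °C. The alcohol attacks a π-allylpalladium cation and no free alkoxide accumulates. This fallback makes no new compound (F0).

Further compounds
F1 | step 6 | 3-methoxy-4-(triisopropylsilyloxy)styrene | C=Cc1ccc(O[Si](C(C)C)(C(C)C)C(C)C)c(OC)c1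
F2 | step 6 | (R)-2-[(S)-{[(E)-3-[3-methoxy-4-(triisopropylsilyloxy)phenyl]prop-2-enyl]oxy}[3-methoxy-4-(triisopropylsilyloxy)phenyl]methyl]oxirane | COc1cc(/C=C/CO[C@@H](c2ccc(O[Si](C(C)C)(C(C)C)C(C)C)c(OC)c2)[C@H]2CO2)ccc1O[Si](C(C)C)(C(C)C)C(C)C
F3 | step 3 | (R)-1-[3-methoxy-4-(triisopropylsilyloxy)phenyl]prop-2-en-1-ol | C=C[C@@H](O)c1ccc(O[Si](C(C)C)(C(C)C)C(C)C)c(OC)c1
F0 | step 4 | none | none
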